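## Structural features

The target (C42H30O23) is a linear heptamer of oxygenated benzene rings A–G joined by six diaryl ether oxygens and carrying seventeen free phenolic hydroxyls. It has no stereocentre, so no stereochemical relationship has to be set. Ring A is a 2,4,6-trihydroxyphenyl end and ring G a 3,4,5-trihydroxyphenyl end. Rings B, D and F are 3,5-dihydroxy-1,4-phenylenedioxy units in which one ether oxygen sits between two hydroxyls, and ring E carries its two ether oxygens on adjacent carbons (C1, C2) with hydroxyls at C3 and C5. Ring C is the most substituted: C1 (oxygen to ring B), C2 (the only C–H), C3, C4 and C5 (three adjacent hydroxyls) and C6 (oxygen to ring D), that is five contiguous oxygenated carbons with the two ether carbons adjacent. The fragile element is the free polyphenol, whose pyrogallol and hydroxyquinol motifs autoxidise to quinones, above all in base; the diaryl ether links are robust, so the hydroxyls are kept as methyl ethers until the last step. The real difficulty is that five of the six ether oxygens are bonded to a carbon with two ortho substituents, and that ring C holds two adjacent ether bonds inside a pentaoxygenated ring. The key step exploits exactly this ring: C1 and C2 are the two carbons of an aryl ynol ether (C1 already bonded to the ring B oxygen), C3 is a ketene carbonyl carbon, and C4, C5 and C6 are the other three carbons of a squarate-derived cyclobutenone (C6 already bonded to the ring D oxygen).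

## Logic of the disconnections

33 ⇒ 32. Sixteen O–CH3 bonds are cut. The free polyphenol is oxidation-prone and the catalogue building blocks are methylated, so all unmasking is left to one final operation. The forward step must cleave alkyl–O bonds sixteen times without touching aryl–O–aryl bonds.

32 ⇒ 27 + 10. Two ring C C–C bonds are cut: C1–C6 (between the two ether carbons) and C2–C3 (between the C–H carbon and the free phenol carbon). Both hindered ring C ether bonds then sit in fragments where they are made by substitution at a vinylic or acetylenic carbon, not by aryl coupling. The heptamer falls into a four-ring and a two-ring piece. The forward step must run a thermal pericyclic cascade with one regiochemical sense.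

27 ⇒ 26 ⇒ 25. The C4 O–CH3 bond and then the C4–H bond are cut, returning the four-carbon unit to the squarate oxidation level. The forward demand is a hydride that attacks only the carbonyl lying across the ring from the aryloxy carbon, and a methylation that avoids both acid and strong base.

25 ⇒ 21 + 23, and 23 ⇒ 22. The two vinylic C–O bonds of the squarate are cut. The ring D to ring C ether is thus made by addition–elimination on a vinylogous acid chloride. The forward step must stop cleanly after one aryloxy group has entered, and the second chloride must be exchanged for methoxy without displacing the aryloxy group.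

10 ⇒ 7 ⇒ 5 + 6. The two acetylenic carbons are traced to 6, and the O–C(sp) bond to addition of the hindered phenoxide of 5 to a chloroalkyne formed in the flask. The forward steps demand an elimination and a lithium–chlorine exchange that leave the methoxyarenes alone, and prompt use of 10.

5 ⇒ 3 ⇒ 1 + 2. The C–OH bond of ring B is traced back to C–CHO, and the A–B ether is cut at the ring B carbon. The doubly ortho-substituted side (1) acts as the phenol nucleophile and the unhindered, formyl-activated bromide (2) as the electrophile. The formyl group serves twice, as activator and as latent hydroxyl.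

21 ⇒ 20. The ring D C–OH bond is traced back to C–Cl. The chloride is a masked phenol that stays inert in the peracid and copper steps before it. The forward step is a catalytic hydroxylation of an electron-rich aryl chloride.

20 ⇒ 16 + 19. The E–F ether is cut at the unhindered ring F carbon, so that the hindered ring E oxygen is again the nucleophile. The forward coupling must engage the bromide of 19 and leave the chloride of 16 untouched.

19 ⇒ 17 + 18. The F–G ether is cut at the ring G carbon; the hindered ring F phenol is the nucleophile and ring G arrives as a boronic acid. The coupling must tolerate the aryl bromide.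

16 ⇒ 14 ⇒ 12 + 13, and 12 ⇒ 11. The ring E C2–OH bond is traced back to C–CHO, and the D–E ether is cut at ring E C1, where the ortho formyl group of 13 activates fluoride displacement by the hindered phenoxide of 12. The chlorine of 12 is placed para to the hydroxyl of 11. This reaches the starting materials 1, 2, 6, 11, 13, 17, 18 and 22.

## Other disconnections considered

Alternative 1: The cut is made at twelve aryl C–OH bonds, which are traced back to formyl groups in dodecaaldehyde A1. Its ether bonds would come from nucleophilic aromatic substitution on fluorinated benzaldehydes. In the forward key step a peracid would convert all twelve aldehydes of A1 to aryl formates by Baeyer–Villiger aryl migration, and methanolysis would release dodecaphenol A2, which still carries five methyl ethers.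
- In favour: the formyl groups both activate each ring for ether formation and stand in for the hydroxyls, so no hindered ether needs a metal-mediated coupling. A2 needs only five O-demethylations against sixteen for 32, which is a clear point for the alternative. The number of steps after the key step is equal (one).
- Against: twelve oxidations must all proceed with aryl and not hydride migration in one flask. Rings bearing two formyl groups are electron-poor until the first has reacted, so carboxylic acid formation and incomplete conversion are to be expected. Every ether oxygen of A1 must still come from a phenol, and a phenoxide with ortho or para formyl groups is a weak nucleophile, so the assembly would need interleaved selective oxidations that conflict with keeping all aldehydes to the end. Ring C of A1 is hexasubstituted with two adjacent aryloxy groups and is no easier to reach than ring C of 32.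
- Comparison: structurally the alternative leaves the assembly linear and changes only the oxidation-state bookkeeping, whereas the chosen plan builds ring C convergently. Mechanistically it trades one pericyclic cascade of uncertain rate for twelve individually reliable but collectively fragile oxidations. In end-game step count the two are equal, and in deprotection burden the alternative is better.

Alternative 2: Ring D is cut at C2–C3 and C5–C6, between each hydroxyl carbon and its ester-bearing neighbour. This gives glutaconate A3 (rings A–C on its enol ether oxygen) and aryloxymalonyl dichloride A4 (rings E–G). In the forward key step the sodium enolate of A3 would be C-acylated twice by A4 and the ring would close to dihydroxy diester A5.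
- In favour: the convergence is the most balanced possible (three rings plus three, the seventh formed in the union), which is better than the two-plus-four union of the chosen plan. The malonyl unit is symmetric, so no regiochemical question arises, again a point where the alternative is at least equal. The ring D hydroxyls arrive free, and both ring D ether bonds exist before the ring does.
- Against: O-acylation and pyranone formation compete with the double C-acylation. A4 has an acidic hydrogen flanked by two acyl chlorides and an aryloxy group and is prone to ketene formation. The hardest ring, ring C, must still be made beforehand inside A3, by addition of a phenol flanked by aryloxy and methoxy groups. A5 needs saponification and double decarboxylation before the fifteen methyl ethers are cleaved, so at least two more operations follow the key step than in the chosen plan.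
- Comparison: structurally the alternative is better balanced but does not simplify ring C. Mechanistically it is ionic, Claisen-type chemistry with a chemoselectivity problem in place of a regioselectivity problem. In step economy after the key step the chosen plan is shorter.

Alternative 3: Ring G is cut at three C–C bonds, giving Cr(CO)5 aryloxy(2-ethoxyvinyl)carbene A6 (rings A–F on the carbene oxygen), ethoxyacetylene A7 and one carbonyl ligand. In the forward key step a Dötz benzannulation would insert A7 and CO and close ring G as 3,5-diethoxy-4-hydroxyphenyl ether A8.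
- In favour: the F–G ether, which on ring F lies between two methoxy groups, is present before ring G exists. Three C–C bonds form in one operation, one more than in the chosen key step. The regiochemistry of alkyne insertion is as well defined as the ynol ether polarisation used in the chosen plan. One step follows the key step, as in the chosen plan.
- Against: the ring that is built is the simplest one, whose trioxygenated phenol is a catalogue compound, so the disconnection removes none of the real difficulty. The route is fully linear, since a six-ring phenol must be completed first. Aryloxy carbene complexes are more labile than alkoxy ones, and a donor-substituted vinyl carbene with an electron-rich alkyne is prone to insertion pathways other than benzannulation. Stoichiometric chromium is needed on the most advanced intermediate. Two ethyl ethers are added to the fourteen methyl ethers to be cleaved.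
- Comparison: structurally the chosen plan places its ring construction where the substitution is worst, the alternative where it is easiest. Mechanistically both are ketene-based benzannulations of comparable uncertainty. In step economy the end games are equal, but the alternative has the longer linear sequence and the heavier metal burden.

Key step: step 15

Assumption: compounds 1, 2, 13, 17 and 18 are taken as catalogue compounds, and every hydroxyl not needed as a nucleophile is carried as its methyl ether so that one reagent unmasks all of them at the end.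

Abbreviations: ArAB = 2,6-dimethoxy-4-(2,4,6-trimethoxyphenoxy)phenyl (the aryl group of 5). ArDG = 4-{3,5-dimethoxy-2-[3,5-dimethoxy-4-(3,4,5-trimethoxyphenoxy)phenoxy]phenoxy}-3,5-dimethoxyphenyl (the aryl group of 21).

## Route

Step 1
Reactants: 1 2,4,6-trimethoxyphenol; 2 4-bromo-2,6-dimethoxybenzaldehyde
Product: 3 2,6-dimethoxy-4-(2,4,6-trimethoxyphenoxy)benzaldehyde
Conditions: CuI (10 mol%), picolinic acid (20 mol%), K3PO4, DMSO, 90 °C, Ar
Reagents that add atoms: none
Why: Ullmann-type diaryl ether coupling under catalysis by monovalent copper; the hindered partner is the phenol, which this ligand system tolerates, and the bromide is unhindered and activated by its para formyl group.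

Step 2
Reactants: 3 2,6-dimethoxy-4-(2,4,6-trimethoxyphenoxy)benzaldehyde
Product: 5 2,6-dimethoxy-4-(2,4,6-trimethoxyphenoxy)phenol (rings A–B phenol), via aryl formate 4 (not isolated)
Conditions: mCPBA, CH2Cl2, 0 °C → rt; aq. NaHCO3 wash; then K2CO3 (cat.), MeOH, rt
Reagents that add atoms: mCPBA, O=C(OO)c1cccc(Cl)c1
Why: Baeyer–Villiger (Dakin-type) oxidation; the aryl group with two ortho methoxy and one para aryloxy donor migrates in preference to hydride, and the formate is methanolysed to the phenol.

Step 3
Reactants: 5 rings A–B phenol; 6 trichloroethylene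
Product: 7 2-{[(E)-1,2-dichloroethenyl]oxy}-1,3-dimethoxy-5-(2,4,6-trimethoxyphenoxy)benzene
Conditions: K2CO3, DMF, 70 °C
Reagents that add atoms: none
Why: Base eliminates HCl from 6 to dichloroacetylene in solution, the phenoxide adds and anti protonation gives the (E)-dichlorovinyl ether; the alkyne carbon is small enough to accept the phenoxide flanked by two methoxy groups.

Step 4
Reactants: 7 (E)-dichlorovinyl ether
Product: 10 2-(ethynyloxy)-1,3-dimethoxy-5-(2,4,6-trimethoxyphenoxy)benzene (rings A–B aryloxyacetylene), via chloroalkyne 8 (not isolated), via lithium acetylide 9 (not isolated)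
Conditions: n-BuLi (2.3 equiv), THF, −78 → −50 °C; then H2O in THF, −78 → 0 °C; used at once
Reagents that add atoms: none
Why: Known conversion of dichlorovinyl ethers to ynol ethers: elimination of HCl, lithium–chlorine exchange and protonation; any ring lithiation at −78 °C would be reversed by the proton quench.

Step 5
Reactants: 11 2,6-dimethoxyphenol
Product: 12 4-chloro-2,6-dimethoxyphenol
Conditions: SO2Cl2 (1.0 equiv), CH2Cl2, 0 °C → rt
Reagents that add atoms: sulfuryl chloride, O=S(=O)(Cl)Cl
Why: Electrophilic aromatic chlorination; both positions ortho to the hydroxyl are blocked, so the hydroxyl directs chlorine to the para carbon.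

Step 6
Reactants: 12 4-chloro-2,6-dimethoxyphenol; 13 2-fluoro-4,6-dimethoxybenzaldehyde
Product: 14 2-(4-chloro-2,6-dimethoxyphenoxy)-4,6-dimethoxybenzaldehyde
Conditions: K2CO3, DMF, 110 °C, N2
Reagents that add atoms: none
Why: Nucleophilic aromatic substitution of fluoride activated by the ortho formyl group; both methoxy groups of 13 are meta to the carbon attacked and do not destabilise the Meisenheimer intermediate, and the aryl chloride is inert.

Step 7
Reactants: 14 2-(4-chloro-2,6-dimethoxyphenoxy)-4,6-dimethoxybenzaldehyde
Product: 16 2-(4-chloro-2,6-dimethoxyphenoxy)-4,6-dimethoxyphenol, via aryl formate 15 (not isolated)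
Conditions: mCPBA, CH2Cl2, 0 °C → rt; aq. NaHCO3 wash; then K2CO3 (cat.), MeOH, rt, N2
Reagents that add atoms: mCPBA, O=C(OO)c1cccc(Cl)c1
Why: Baeyer–Villiger (Dakin-type) oxidation of a 2,4,6-trioxygenated benzaldehyde, for which aryl migration is strongly favoured; the electron-rich phenol is handled under nitrogen.

Step 8
Reactants: 17 4-bromo-2,6-dimethoxyphenol; 18 3,4,5-trimethoxyphenylboronic acid
Product: 19 5-bromo-1,3-dimethoxy-2-(3,4,5-trimethoxyphenoxy)benzene
Conditions: Cu(OAc)2 (2 equiv), pyridine, 4 Å MS, CH2Cl2, rt, dry air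
Reagents that add atoms: none
Why: Chan–Lam–Evans coupling, in which the aryl group passes from boron to divalent copper and the C–O bond forms from trivalent copper; doubly ortho-substituted phenols are good substrates and the aryl bromide is untouched at room temperature.

Step 9
Reactants: 16 2-(4-chloro-2,6-dimethoxyphenoxy)-4,6-dimethoxyphenol; 19 5-bromo-1,3-dimethoxy-2-(3,4,5-trimethoxyphenoxy)benzene
Product: 20 5-chloro-2-{3,5-dimethoxy-2-[3,5-dimethoxy-4-(3,4,5-trimethoxyphenoxy)phenoxy]phenoxy}-1,3-dimethoxybenzene (rings D–G aryl chloride)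
Conditions: CuI (20 mol%), picolinic acid (40 mol%), K3PO4, DMSO, 100 °C, Ar
Reagents that add atoms: none
Why: Ullmann-type coupling with the hindered oxygen again as the nucleophile and the unhindered bromide as electrophile; under copper catalysis at this temperature the aryl bromide reacts and the aryl chloride of ring D does not.

Step 10
Reactants: 20 rings D–G aryl chloride
Product: 21 4-{3,5-dimethoxy-2-[3,5-dimethoxy-4-(3,4,5-trimethoxyphenoxy)phenoxy]phenoxy}-3,5-dimethoxyphenol (rings D–G phenol)
Conditions: Pd2(dba)3 (2 mol%), tBuXPhos (8 mol%), KOH, 1,4-dioxane/H2O, 100 °C; then aq. HCl to pH 4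
Reagents that add atoms: potassium hydroxide, [K+].[OH-]
Why: Palladium-catalysed hydroxylation of an aryl chloride: oxidative addition to zerovalent palladium, exchange for hydroxide and C–O reductive elimination promoted by the bulky biarylphosphine; the chlorine is flanked only by hydrogens.

Step 11
Reactants: 22 squaric acid
Product: 23 squaric acid dichloride (3,4-dichlorocyclobut-3-ene-1,2-dione)
Conditions: (COCl)2 (2.2 equiv), DMF (cat.), CH2Cl2, rt → 40 °C
Reagents that add atoms: oxalyl chloride, O=C(Cl)C(=O)Cl
Why: Known conversion of the vinylogous diacid to its dichloride through the Vilsmeier-type chloroiminium species.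

Step 12
Reactants: 23 squaric acid dichloride; 21 rings D–G phenol
Product: 25 3-methoxy-4-(ArDG-oxy)cyclobut-3-ene-1,2-dione (mixed squarate), via chlorosquarate 24 (not isolated)
Conditions: 21, Et3N (1.05 equiv), added to 23 (1.5 equiv), THF, −78 → −30 °C; then MeOH (5 equiv), Et3N (2 equiv), −78 → 0 °C
Reagents that add atoms: methanol, CO
Why: Two successive addition–eliminations on a vinylogous acid chloride; the first aryloxy group deactivates the remaining chloride, so mono-substitution is controllable, and the chloride still reacts with methanol far faster than the vinylogous aryl ester does.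

Step 13
Reactants: 25 mixed squarate
Product: 26 racemic 4-hydroxy-3-methoxy-2-(ArDG-oxy)cyclobut-2-en-1-one
Conditions: LiAlH(OtBu)3 (1.1 equiv), THF, −78 °C; aq. NH4Cl
Reagents that add atoms: none
Why: 1,2-Hydride reduction of a squarate ester; the carbonyl conjugated with the weaker aryloxy donor (the one next to the methoxy carbon) is the more electrophilic and the less shielded, while the carbonyl that is the vinylogous ester of the methoxy group should be spared; the new stereocentre is formed racemic and is erased in step 15.

Step 14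
Reactants: 26 racemic 4-hydroxy-3-methoxy-2-(ArDG-oxy)cyclobut-2-en-1-one
Product: 27 racemic 3,4-dimethoxy-2-(ArDG-oxy)cyclobut-2-en-1-one
Conditions: MeI (excess), Ag2O, 4 Å MS, MeCN, rt, dark
Reagents that add atoms: iodomethane, CI
Why: Silver-oxide-mediated O-methylation, the standard way to etherify 4-hydroxycyclobutenones, avoids both the acid that would trigger loss of alcohol and the strong base that would open the ring.

Step 15
Reactants: 27 racemic 3,4-dimethoxy-2-(ArDG-oxy)cyclobut-2-en-1-one; 10 rings A–B aryloxyacetylene
Product: 32 2,3-dimethoxy-4-(ArDG-oxy)-5-(ArAB-oxy)phenol (heptamer with one free ring C hydroxyl and sixteen methyl ethers), via vinylketene 28 (not isolated), via vinylcyclobutenone 29 (not isolated), via dienylketene 30 (not isolated), via cyclohexadienone 31 (not isolated)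
Conditions: 10 (2 equiv), PhMe (0.3 M), 80 °C then 110 °C, Ar, sealed tube; then K2CO3, MeOH, rt
Reagents that add atoms: none
Why: Heating opens 27 by a reversible 4-electron conrotatory electrocyclic reaction (the C4 methoxy group turning outward) to vinylketene 28, whose ketene C=C adds the ynol ether 10 in a [2+2] cycloaddition to give 29. A second 4-electron opening gives dienylketene 30, ring C closes by 6-electron disrotatory electrocyclization between the ketene carbon and the methoxyvinyl terminus to dienone 31, and enolisation gives 32. The closest known reaction is the Danheiser benzannulation of cyclobutenones with alkoxy- and siloxyacetylenes; the aryl ynol ether belongs to the same class, is less nucleophilic, but has no β-hydrogen and so cannot lose ketene by a retro-ene path at these temperatures. No stereocentre survives: the C4 centre of 27 and the quaternary centre of 29 are erased on aromatisation. The step needs one regiochemistry, secured by the polarisation of the ynol ether: its unsubstituted carbon is the nucleophile and bonds to the ketene carbonyl carbon, so the ring B ether carbon ends up next to the ring D ether carbon and the C–H next to the new phenol. Excess 10 limits capture of the ketene by the product phenol, and the basic methanol treatment cleaves any aryl ester formed that way.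

Step 16
Reactants: 32 heptamer monophenol hexadecamethyl ether
Product: 33 CNP0351377.0 (heptamer of rings A–G with seventeen free hydroxyls)
Conditions: BBr3 (40 equiv, 1 M in CH2Cl2), CH2Cl2, −78 °C → rt, Ar; MeOH then H2O, 0 °C; degassed reversed-phase chromatography
Reagents that add atoms: none
Why: Lewis acid O-demethylation: bromide attacks the methyl group of each boron-complexed aryl methyl ether, while diaryl ethers offer no such carbon and are not cleaved; hydrolysis of the aryl borates releases the phenols under acidic, non-oxidising conditions.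

## Compound list

1 | 2,4,6-trimethoxyphenol | COc1cc(OC)c(O)c(OC)c1 | starting material
2 | 4-bromo-2,6-dimethoxybenzaldehyde | COc1cc(Br)cc(OC)c1C=O | starting material
3 | 2,6-dimethoxy-4-(2,4,6-trimethoxyphenoxy)benzaldehyde | COc1cc(Oc2c(OC)cc(OC)cc2OC)cc(OC)c1C=O | intermediate
4 | 2,6-dimethoxy-4-(2,4,6-trimethoxyphenoxy)phenyl formate (not isolated) | COc1cc(Oc2c(OC)cc(OC)cc2OC)cc(OC)c1OC=O | intermediate
5 | 2,6-dimethoxy-4-(2,4,6-trimethoxyphenoxy)phenol (rings A–B phenol) | COc1cc(Oc2c(OC)cc(OC)cc2OC)cc(OC)c1O | intermediate
6 | trichloroethylene | ClC=C(Cl)Cl | starting material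
7 | 2-{[(E)-1,2-dichloroethenyl]oxy}-1,3-dimethoxy-5-(2,4,6-trimethoxyphenoxy)benzene | Cl/C=C(/Cl)Oc1c(OC)cc(Oc2c(OC)cc(OC)cc2OC)cc1OC | intermediate
8 | 2-(chloroethynyloxy)-1,3-dimethoxy-5-(2,4,6-trimethoxyphenoxy)benzene (not isolated) | ClC#COc1c(OC)cc(Oc2c(OC)cc(OC)cc2OC)cc1OC | intermediate
9 | lithium 2-(ArAB-oxy)ethynide (not isolated) | [Li]C#COc1c(OC)cc(Oc2c(OC)cc(OC)cc2OC)cc1OC | intermediate
10 | 2-(ethynyloxy)-1,3-dimethoxy-5-(2,4,6-trimethoxyphenoxy)benzene (rings A–B aryloxyacetylene) | C#COc1c(OC)cc(Oc2c(OC)cc(OC)cc2OC)cc1OC | intermediate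
11 | 2,6-dimethoxyphenol | COc1cccc(OC)c1O | starting material
12 | 4-chloro-2,6-dimethoxyphenol | COc1cc(Cl)cc(OC)c1O | intermediate
13 | 2-fluoro-4,6-dimethoxybenzaldehyde | COc1cc(F)c(C=O)c(OC)c1 | starting material
14 | 2-(4-chloro-2,6-dimethoxyphenoxy)-4,6-dimethoxybenzaldehyde | COc1cc(OC)c(C=O)c(Oc2c(OC)cc(Cl)cc2OC)c1 | intermediate
15 | 2-(4-chloro-2,6-dimethoxyphenoxy)-4,6-dimethoxyphenyl formate (not isolated) | COc1cc(OC)c(OC=O)c(Oc2c(OC)cc(Cl)cc2OC)c1 | intermediate
16 | 2-(4-chloro-2,6-dimethoxyphenoxy)-4,6-dimethoxyphenol | COc1cc(OC)c(O)c(Oc2c(OC)cc(Cl)cc2OC)c1 | intermediate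
17 | 4-bromo-2,6-dimethoxyphenol | COc1cc(Br)cc(OC)c1O | starting material
18 | 3,4,5-trimethoxyphenylboronic acid | COc1cc(B(O)O)cc(OC)c1OC | starting material
19 | 5-bromo-1,3-dimethoxy-2-(3,4,5-trimethoxyphenoxy)benzene | COc1cc(Br)cc(OC)c1Oc1cc(OC)c(OC)c(OC)c1 | intermediate
20 | 5-chloro-2-{3,5-dimethoxy-2-[3,5-dimethoxy-4-(3,4,5-trimethoxyphenoxy)phenoxy]phenoxy}-1,3-dimethoxybenzene (rings D–G aryl chloride) | COc1cc(Cl)cc(OC)c1Oc1cc(OC)cc(OC)c1Oc1cc(OC)c(Oc2cc(OC)c(OC)c(OC)c2)c(OC)c1 | intermediate
21 | 4-{3,5-dimethoxy-2-[3,5-dimethoxy-4-(3,4,5-trimethoxyphenoxy)phenoxy]phenoxy}-3,5-dimethoxyphenol (rings D–G phenol) | COc1cc(O)cc(OC)c1Oc1cc(OC)cc(OC)c1Oc1cc(OC)c(Oc2cc(OC)c(OC)c(OC)c2)c(OC)c1 | intermediate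
22 | squaric acid | OC1=C(O)C(=O)C1=O | starting material
23 | squaric acid dichloride (3,4-dichlorocyclobut-3-ene-1,2-dione) | ClC1=C(Cl)C(=O)C1=O | intermediate
24 | 3-chloro-4-(ArDG-oxy)cyclobut-3-ene-1,2-dione (not isolated) | O=C1C(=O)C(Cl)=C1Oc1cc(OC)c(Oc2cc(OC)cc(OC)c2Oc2cc(OC)c(Oc3cc(OC)c(OC)c(OC)c3)c(OC)c2)c(OC)c1 | intermediate
25 | 3-methoxy-4-(ArDG-oxy)cyclobut-3-ene-1,2-dione | COC1=C(Oc2cc(OC)c(Oc3cc(OC)cc(OC)c3Oc3cc(OC)c(Oc4cc(OC)c(OC)c(OC)c4)c(OC)c3)c(OC)c2)C(=O)C1=O | intermediate
26 | racemic 4-hydroxy-3-methoxy-2-(ArDG-oxy)cyclobut-2-en-1-one | COC1=C(Oc2cc(OC)c(Oc3cc(OC)cc(OC)c3Oc3cc(OC)c(Oc4cc(OC)c(OC)c(OC)c4)c(OC)c3)c(OC)c2)C(=O)C1O | intermediate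
27 | racemic 3,4-dimethoxy-2-(ArDG-oxy)cyclobut-2-en-1-one | COC1C(=O)C(Oc2cc(OC)c(Oc3cc(OC)cc(OC)c3Oc3cc(OC)c(Oc4cc(OC)c(OC)c(OC)c4)c(OC)c3)c(OC)c2)=C1OC | intermediate
28 | (3Z)-3,4-dimethoxy-2-(ArDG-oxy)buta-1,3-dien-1-one, the vinylketene (not isolated) | CO/C=C(OC)/C(Oc1cc(OC)c(Oc2cc(OC)cc(OC)c2Oc2cc(OC)c(Oc3cc(OC)c(OC)c(OC)c3)c(OC)c2)c(OC)c1)=C=O | intermediate
29 | racemic 4-[(Z)-1,2-dimethoxyethenyl]-3-(ArAB-oxy)-4-(ArDG-oxy)cyclobut-2-en-1-one (not isolated) | CO/C=C(OC)/C1(Oc2cc(OC)c(Oc3cc(OC)cc(OC)c3Oc3cc(OC)c(Oc4cc(OC)c(OC)c(OC)c4)c(OC)c3)c(OC)c2)C(Oc2c(OC)cc(Oc3c(OC)cc(OC)cc3OC)cc2OC)=CC1=O | intermediate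
30 | (3Z,5Z)-5,6-dimethoxy-3-(ArAB-oxy)-4-(ArDG-oxy)hexa-1,3,5-trien-1-one, the dienylketene (not isolated) | O=C=C/C(Oc1c(OC)cc(Oc2c(OC)cc(OC)cc2OC)cc1OC)=C(Oc1cc(OC)c(Oc2cc(OC)cc(OC)c2Oc2cc(OC)c(Oc3cc(OC)c(OC)c(OC)c3)c(OC)c2)c(OC)c1)\C(OC)=C\OC | intermediate
31 | racemic 5,6-dimethoxy-3-(ArAB-oxy)-4-(ArDG-oxy)cyclohexa-2,4-dien-1-one (not isolated) | COC1C(=O)C=C(Oc2c(OC)cc(Oc3c(OC)cc(OC)cc3OC)cc2OC)C(Oc2cc(OC)c(Oc3cc(OC)cc(OC)c3Oc3cc(OC)c(Oc4cc(OC)c(OC)c(OC)c4)c(OC)c3)c(OC)c2)=C1OC | intermediate
32 | 2,3-dimethoxy-4-(ArDG-oxy)-5-(ArAB-oxy)phenol (heptamer, one free ring C hydroxyl, sixteen methyl ethers) | Oc1cc(Oc2c(OC)cc(Oc3c(OC)cc(OC)cc3OC)cc2OC)c(Oc2cc(OC)c(Oc3cc(OC)cc(OC)c3Oc3cc(OC)c(Oc4cc(OC)c(OC)c(OC)c4)c(OC)c3)c(OC)c2)c(OC)c1OC | intermediate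
33 | CNP0351377.0 (heptamer of rings A–G, seventeen free hydroxyls) | Oc1cc(O)c(Oc2cc(O)c(Oc3cc(O)c(O)c(O)c3Oc3cc(O)c(Oc4cc(O)cc(O)c4Oc4cc(O)c(Oc5cc(O)c(O)c(O)c5)c(O)c4)c(O)c3)c(O)c2)c(O)c1 | target

## Step count and least certain steps

Total: 16 steps. Longest linear sequence: 10 steps (11 → 12 → 14 → 16 → 20 → 21 → 25 → 26 → 27 → 32 → 33; steps 5, 6, 7, 9, 10, 12, 13, 14, 15, 16).

**Step 15 (key step).** The cycloaddition between an oxygen-rich, crowded and therefore weakly electrophilic ketene and a moderately nucleophilic aryl ynol ether may be slow. The ketene could then be diverted into dimerisation, acylation of the product phenol or intramolecular acylation of the electron-rich ring D ortho carbon, while the alkyne oligomerises on prolonged heating. The fallback gives up ring construction and makes ring C ethers by classical substitution; it sets out from 5 and 20 and comes back at 33.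
- Rieche formylation (Cl2CHOMe, TiCl4, CH2Cl2, 0 °C) of 5-fluoro-1,2,3-trimethoxybenzene, whose two free positions are equivalent, would give 6-fluoro-2,3,4-trimethoxybenzaldehyde F1.
- The phenoxide of 5 (Cs2CO3, DMSO, 120 °C) would displace the formyl-activated fluoride to give 2,3,4-trimethoxy-6-(ArAB-oxy)benzaldehyde F2.
- Dakin oxidation (mCPBA, then K2CO3/MeOH) would pass through 2,3,4-trimethoxy-6-(ArAB-oxy)phenyl formate F3 to 2,3,4-trimethoxy-6-(ArAB-oxy)phenol F4.
- Palladium-catalysed C–O coupling of F4 with chloride 20 (Pd(OAc)2, tBuXPhos, K3PO4, PhMe, 100 °C) would give the heptadecamethyl ether of the target F5.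
- The conditions of step 16 would then convert F5 to 33.

**Step 13.** The two squarate carbonyls may be discriminated poorly, or hydride may add in conjugate fashion with loss of aryloxide. The fallback removes the regiochemical question by symmetry; it sets out from 21 and 23 and comes back at 27.
- Two equivalents of 21 with 23 (Et3N, THF, 0 °C) would give 3,4-bis(ArDG-oxy)cyclobut-3-ene-1,2-dione F6.
- LiAlH(OtBu)3 at −78 °C, acting on two equivalent carbonyls, would give racemic 4-hydroxy-2,3-bis(ArDG-oxy)cyclobut-2-en-1-one F7.
- MeI/Ag2O would give racemic 4-methoxy-2,3-bis(ArDG-oxy)cyclobut-2-en-1-one F8.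
- MeOH with K2CO3 (cat.) at 0 °C would exchange only the aryloxy group at C3, the β-carbon of the enone, by addition–elimination. This gives 27 and returns one equivalent of 21 for reuse.

**Step 9.** Oxidative addition and aryloxide exchange at an electron-rich bromide with a doubly ortho-substituted, oxidation-prone phenol may be sluggish, so that protodebromination and phenol degradation outrun the coupling. The fallback forms the E–F ether without copper and attaches ring G afterwards; it sets out from 16 and comes back at 20.
- Nucleophilic aromatic substitution of 16 on 4-fluoro-2,6-dimethoxybenzaldehyde (Cs2CO3, DMSO, 110 °C) would give 4-[2-(4-chloro-2,6-dimethoxyphenoxy)-4,6-dimethoxyphenoxy]-2,6-dimethoxybenzaldehyde F9.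
- Dakin oxidation would pass through 4-[2-(4-chloro-2,6-dimethoxyphenoxy)-4,6-dimethoxyphenoxy]-2,6-dimethoxyphenyl formate F10 to 4-[2-(4-chloro-2,6-dimethoxyphenoxy)-4,6-dimethoxyphenoxy]-2,6-dimethoxyphenol F11.
- Chan–Lam coupling of F11 with 18 under the conditions of step 8 would give 20.

**Step 16.** Cleavage may stall at the crowded methoxy groups once insoluble polyborates form, and the free polyphenol may be oxidised during purification. The fallback changes the isolation strategy to derivatise, purify and release; it sets out from 32 and comes back at 33.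
- The crude demethylation product would be peracetylated (Ac2O, pyridine, Ar) to the heptadecaacetate of the target F12, which is stable and can be chromatographed on silica.
- Incompletely demethylated material separated at this stage would be resubmitted to demethylation.
- Degassed acidic methanolysis (AcCl in MeOH, 0 °C → rt) of F12 would release 33.

## Further compounds

F1 | step 15 | 6-fluoro-2,3,4-trimethoxybenzaldehyde | COc1cc(F)c(C=O)c(OC)c1OC
F2 | step 15 | 2,3,4-trimethoxy-6-(ArAB-oxy)benzaldehyde | COc1cc(Oc2c(OC)cc(Oc3c(OC)cc(OC)cc3OC)cc2OC)c(C=O)c(OC)c1OC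
F3 | step 15 | 2,3,4-trimethoxy-6-(ArAB-oxy)phenyl formate | COc1cc(Oc2c(OC)cc(Oc3c(OC)cc(OC)cc3OC)cc2OC)c(OC=O)c(OC)c1OC
F4 | step 15 | 2,3,4-trimethoxy-6-(ArAB-oxy)phenol | COc1cc(Oc2c(OC)cc(Oc3c(OC)cc(OC)cc3OC)cc2OC)c(O)c(OC)c1OC
F5 | step 15 | heptadecamethyl ether of the target | COc1cc(Oc2c(OC)cc(Oc3c(OC)cc(OC)cc3OC)cc2OC)c(Oc2cc(OC)c(Oc3cc(OC)cc(OC)c3Oc3cc(OC)c(Oc4cc(OC)c(OC)c(OC)c4)c(OC)c3)c(OC)c2)c(OC)c1OC
F6 | step 13 | 3,4-bis(ArDG-oxy)cyclobut-3-ene-1,2-dione | O=C1C(=O)C(Oc2cc(OC)c(Oc3cc(OC)cc(OC)c3Oc3cc(OC)c(Oc4cc(OC)c(OC)c(OC)c4)c(OC)c3)c(OC)c2)=C1Oc1cc(OC)c(Oc2cc(OC)cc(OC)c2Oc2cc(OC)c(Oc3cc(OC)c(OC)c(OC)c3)c(OC)c2)c(OC)c1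
F7 | step 13 | racemic 4-hydroxy-2,3-bis(ArDG-oxy)cyclobut-2-en-1-one | OC1C(=O)C(Oc2cc(OC)c(Oc3cc(OC)cc(OC)c3Oc3cc(OC)c(Oc4cc(OC)c(OC)c(OC)c4)c(OC)c3)c(OC)c2)=C1Oc1cc(OC)c(Oc2cc(OC)cc(OC)c2Oc2cc(OC)c(Oc3cc(OC)c(OC)c(OC)c3)c(OC)c2)c(OC)c1
F8 | step 13 | racemic 4-methoxy-2,3-bis(ArDG-oxy)cyclobut-2-en-1-one | COC1C(=O)C(Oc2cc(OC)c(Oc3cc(OC)cc(OC)c3Oc3cc(OC)c(Oc4cc(OC)c(OC)c(OC)c4)c(OC)c3)c(OC)c2)=C1Oc1cc(OC)c(Oc2cc(OC)cc(OC)c2Oc2cc(OC)c(Oc3cc(OC)c(OC)c(OC)c3)c(OC)c2)c(OC)c1
F9 | step 9 | 4-[2-(4-chloro-2,6-dimethoxyphenoxy)-4,6-dimethoxyphenoxy]-2,6-dimethoxybenzaldehyde | COc1cc(Cl)cc(OC)c1Oc1cc(OC)cc(OC)c1Oc1cc(OC)c(C=O)c(OC)c1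
F10 | step 9 | 4-[2-(4-chloro-2,6-dimethoxyphenoxy)-4,6-dimethoxyphenoxy]-2,6-dimethoxyphenyl formate | COc1cc(Cl)cc(OC)c1Oc1cc(OC)cc(OC)c1Oc1cc(OC)c(OC=O)c(OC)c1
F11 | step 9 | 4-[2-(4-chloro-2,6-dimethoxyphenoxy)-4,6-dimethoxyphenoxy]-2,6-dimethoxyphenol | COc1cc(Cl)cc(OC)c1Oc1cc(OC)cc(OC)c1Oc1cc(OC)c(O)c(OC)c1
F12 | step 16 | heptadecaacetate of the target | CC(=O)Oc1cc(OC(C)=O)c(Oc2cc(OC(C)=O)c(Oc3cc(OC(C)=O)c(OC(C)=O)c(OC(C)=O)c3Oc3cc(OC(C)=O)c(Oc4cc(OC(C)=O)cc(OC(C)=O)c4Oc4cc(OC(C)=O)c(Oc5cc(OC(C)=O)c(OC(C)=O)c(OC(C)=O)c5)c(OC(C)=O)c4)c(OC(C)=O)c3)c(OC(C)=O)c2)c(OC(C)=O)c1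
A1 | alternative 1 | heptameric polyether dodecaaldehyde with five methyl ethers | COc1cc(C=O)c(Oc2cc(C=O)c(Oc3cc(C=O)c(OC)c(C=O)c3Oc3cc(C=O)c(Oc4cc(C=O)cc(C=O)c4Oc4cc(C=O)c(Oc5cc(OC)c(OC)c(OC)c5)c(C=O)c4)c(C=O)c3)c(C=O)c2)c(C=O)c1
A2 | alternative 1 | heptamer dodecaphenol with five methyl ethers | COc1cc(O)c(Oc2cc(O)c(Oc3cc(O)c(OC)c(O)c3Oc3cc(O)c(Oc4cc(O)cc(O)c4Oc4cc(O)c(Oc5cc(OC)c(OC)c(OC)c5)c(O)c4)c(O)c3)c(O)c2)c(O)c1
A3 | alternative 2 | dimethyl 3-(rings A–C aryloxy)pent-2-enedioate (mixture of double-bond isomers) | COC(=O)CC(=CC(=O)OC)Oc1c(Oc2c(OC)cc(Oc3c(OC)cc(OC)cc3OC)cc2OC)cc(OC)c(OC)c1OC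
A4 | alternative 2 | 2-(rings E–G aryloxy)malonyl dichloride | O=C(Cl)C(Oc1cc(OC)cc(OC)c1Oc1cc(OC)c(Oc2cc(OC)c(OC)c(OC)c2)c(OC)c1)C(=O)Cl
A5 | alternative 2 | heptamer with ring D as dihydroxy diester and fifteen methyl ethers | COC(=O)c1c(O)c(Oc2cc(OC)cc(OC)c2Oc2cc(OC)c(Oc3cc(OC)c(OC)c(OC)c3)c(OC)c2)c(O)c(C(=O)OC)c1Oc1c(Oc2c(OC)cc(Oc3c(OC)cc(OC)cc3OC)cc2OC)cc(OC)c(OC)c1OC
A6 | alternative 3 | pentacarbonyl[(rings A–F aryloxy)((E)-2-ethoxyethenyl)methylidene]chromium | CCO/C=C/C(Oc1c(OC)cc(Oc2c(Oc3c(OC)cc(Oc4c(Oc5c(OC)cc(Oc6c(OC)cc(OC)cc6OC)cc5OC)cc(OC)c(OC)c4OC)cc3OC)cc(OC)cc2OC)cc1OC)=[Cr](=C=O)(=C=O)(=C=O)(=C=O)=C=O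
A7 | alternative 3 | ethoxyacetylene | CCOC#C
A8 | alternative 3 | heptamer with ring G as 3,5-diethoxy-4-hydroxyphenyl and fourteen methyl ethers | CCOc1cc(Oc2c(OC)cc(Oc3c(Oc4c(OC)cc(Oc5c(Oc6c(OC)cc(Oc7c(OC)cc(OC)cc7OC)cc6OC)cc(OC)c(OC)c5OC)cc4OC)cc(OC)cc3OC)cc2OC)cc(OCC)c1O
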